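(All constants were set for the occasion; what happens was integrated by code.)

The constants of this flask, read as half-lives, form a ladder, and I climb it from the fastest rung.

    partner + target ⇌ idle adduct, settled at all times (K1 = 3.46 /M)
    2 solid substrate → homo dimer (k2 = 0.0342 /M/min)
    solid substrate ⇌ dissolved substrate, rate k3*(cs3 - [dissolved substrate]) while solid is left; crystals form when [dissolved substrate] > cs3 (cs3 = 0.52 M, k3 = 0.736 /min)
    dissolved substrate + partner → target (k4 = 0.0366 /M/min)
    target ⇌ isomer of the product (K5 = 1.1, k5 = 0.471 /min)

solid substrate 1.1 M; partner 1.10 M; time 30 min

- target and idle adduct together at 30 min, in percent of the solid substrate charged
- the change that raises the amount of target and idle adduct together at 30 min, in percent of the solid substrate charged most ("none" if none brings more than 2 percentage points) (autumn / noon / winter / none)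
- amount of target and idle adduct together at 30 min, in percent of the solid substrate charged, after autumn

1. The adduct balance is fast as stated. Target and isomer of the product relax with a half-life of 0.771 min, short against the 30 min run.

2. The solution approaches its solubility with a half-life of 0.942 min, which is not a half-life of the solid, while dissolved substrate lasts 17 min against charged partner. So while solid lasts, the solution stands near its solubility, and noon should add little.

3. Dimerisation has a first half-life of 13.3 min, longer than that approach to solubility, so I treat it as a side loss.

4. Coupling is the rate-limiting step. I carry the saturated draw, the product made in the run at solubility and charged partner, as a percentage of the solid charged: 57.1 %.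

5. At solubility, partner has a pseudo-first-order half-life of 36.4 min, longer than the run. I let free partner fall to half, so its mean factor is 0.750.

6. At that half, the balances put a share 0.725 of the product in target and idle adduct. My y is therefore 31.1 %.

7. Autumn doubles the draw to 114 %, above the charge, so I give no figure for yb. Winter lifts the solubility to 1.04 M, just below the charge of 1.1 M, so I expect no solid to stay to hold the solution there, and I do not double the draw for it. I choose autumn.

8. The forecast gives y 25.5 %, below mine, with “solid running out at about 28 min”. It also chooses autumn, with yb 50 %.

9. The simulation gives y 26.5 % and best autumn, with yb 50.7 %. The gains are 24 percentage points for autumn, 5.3 points for winter and 0.61 points for noon.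

10. The neighbouring flask holds 0.28 M of partner, 0.255 equiv to the solid substrate. Its saturated draw is 14.5 %. With the same mean factor and a share of 0.574, the reckoning gives 6.24 %. That neighbouring flask shows 5.97 %, with 17.0 % of the solid substrate left. Its dissolved substrate stands at 46.9 % of the solid charged, and its solubility corresponds to 47.3 %.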